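Numbering: ring C1 (C=O), C2=C3, C4 (OAc), C5 (OH); side chain C6 (OAc), C7 onward. Everything rests on disconnecting C6–C7. The key step exploits the contiguous oxygenated triad C4–C5–C6 straddling the five-membered ring, read as a 2,3-epoxy alcohol. In one flask ditetradecylzinc adds to the flat, achiral enal 4 under (−)-MIB catalysis, forming C6–C7 and setting C6. The resulting zinc allyloxide then directs Ti(OiPr)4/TBHP epoxidation of ring alkene C4=C5, setting C5 and C4. The precursor is a stereocentre-free cyclopentenecarbaldehyde with C1 masked as a dioxolane. Ketal removal, acetylation, dehydrogenation and invertive acetolysis at C4 complete the target.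

Key step: step 4

Assumption: 2-bromocyclopent-2-en-1-one (1) and 1-iodotetradecane (5) are treated as catalogue compounds; 1 is otherwise one step from cyclopent-2-en-1-one (Br2, then Et3N). (−)-MIB is (2S)-(−)-3-exo-morpholinoisoborneol.

Step 1
Reactants: 1 2-bromocyclopent-2-en-1-one
Product: 2 6-bromo-1,4-dioxaspiro[4.4]non-6-ene (ethylene ketal of 1)
Conditions: HOCH2CH2OH, p-TsOH·H2O (cat.), benzene, reflux, Dean–Stark trap
Reagents that add atoms: ethylene glycol, OCCO
Why: Acid-catalysed ketalisation with azeotropic removal of water is the standard way to turn a 2-bromoenone into an α-ketovinyl anion precursor, the bromine keeping the alkene in place; no stereocentre is formed.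

Step 2
Reactants: 2 6-bromo-1,4-dioxaspiro[4.4]non-6-ene
Product: 4 1,4-dioxaspiro[4.4]non-6-ene-6-carbaldehyde, via vinyllithium 3 (not isolated)
Conditions: n-BuLi, THF, −78 °C; DMF, −78 °C to 0 °C; H2O quench
Reagents that add atoms: N,N-dimethylformamide, CN(C)C=O
Why: Bromine–lithium exchange is faster than any attack on the ketal and gives vinyllithium 3, which is formylated by DMF (Bouveault aldehyde synthesis), and the neutral quench keeps the allylic ketal intact.

Step 3
Reactants: 5 1-iodotetradecane
Product: 6 ditetradecylzinc
Conditions: Et2Zn (neat, excess), 50 °C; volatiles stripped at 50 °C/0.1 mmHg; residue taken up in toluene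
Reagents that add atoms: diethylzinc, CC[Zn]CC
Why: Iodine–zinc exchange is driven to the dialkylzinc by stripping volatile EtI and Et2Zn and gives a salt-free and copper-free reagent, which matters because lithium or magnesium halides would open a racemic background pathway in step 4.

Step 4
Reactants: 4 1,4-dioxaspiro[4.4]non-6-ene-6-carbaldehyde; 6 ditetradecylzinc
Product: 8 (1S)-1-[(1S,5S)-spiro[6-oxabicyclo[3.1.0]hexane-2,2'-[1,3]dioxolan]-1-yl]pentadecan-1-ol (epoxy alcohol; oxirane oxygen bridging C4 and C5), via zinc allyloxide 7 (not isolated)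
Conditions: 6 (2 equiv), (−)-MIB (5 mol %), toluene–hexanes, 0 °C; then TBHP (decane solution, excess), Ti(OiPr)4 (20 mol %), −20 °C to rt; aqueous work-up
Reagents that add atoms: tert-butyl hydroperoxide, CC(C)(C)OO
Why: The zinc amino-alkoxide formed from (−)-MIB and 6 binds a second molecule of 6 and the aldehyde in the bimetallic six-membered transition state known for amino-alcohol-catalysed dialkylzinc additions and transfers a tetradecyl group to the Si face of the C6 carbonyl of 4 in a 1,2-sense, which forms C6–C7 and gives the (S)-zinc allyloxide 7. TBHP then converts the remaining Zn–C bonds into zinc tert-butylperoxide, Ti(OiPr)4 gathers allyloxide and peroxide on tetravalent titanium, and oxygen is passed to the only alkene, C4=C5 of the five-membered ring. The closest known reaction type is the one-pot asymmetric dialkylzinc addition to α-substituted enals followed by titanium-mediated directed epoxidation of the zinc allyloxide, a relative of the Sharpless epoxidation. The oxirane is closed by concerted syn oxygen-atom transfer, so it is cis-fused to the ring at C4 and C5 and no ionic ring closure is involved. C6 is controlled by the catalyst, whereas C5 and C4 are controlled by C6, because in the reactive rotamer the C6–O–metal bond stands over one alkene face while the C6–H bond, not the chain, lies next to the fully substituted ketal carbon C1 (minimised A1,2 strain), which should give the erythro epoxy alcohol with the 5S,6S relationship of the target. The step needs enantioface, diastereoface and chemoselectivity, secured respectively by ligand-accelerated catalysis with salt-free 6, by the bulky spiro-dioxolane geminal to the carbinol, and by the inertness of the ketal to zinc and titanium alkoxides.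

Step 5
Reactants: 8 epoxy alcohol ketal
Product: 9 (1S,5S)-1-[(1S)-1-hydroxypentadecyl]-6-oxabicyclo[3.1.0]hexan-2-one
Conditions: PPTS (0.3 equiv), acetone–H2O (10:1), 55 °C
Reagents that add atoms: water, O
Why: Acid-catalysed ketal hydrolysis; the oxirane should survive the weak acid because ionisation at C5 is disfavoured by the flanking oxygenated carbons C1 and C6 and C4 is shielded by its quaternary neighbour, and no stereocentre is touched.

Step 6
Reactants: 9 epoxy hydroxy ketone
Product: 10 (1S)-1-[(1R,5S)-2-oxo-6-oxabicyclo[3.1.0]hexan-1-yl]pentadecyl acetate (same spatial arrangement as 9; the C5 descriptor changes only through CIP priorities)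
Conditions: Ac2O, pyridine, DMAP (cat.), CH2Cl2, 0 °C to rt
Reagents that add atoms: acetic anhydride, CC(=O)OC(C)=O
Why: DMAP-catalysed O-acylation of the only hydroxyl group; retro-aldol loss of the chain is blocked because it would need an enolate at the oxirane carbon C5, so C6 keeps its configuration.

Step 7
Reactants: 10 epoxy ketone acetate
Product: 13 (1S)-1-[(1S,5S)-2-oxo-6-oxabicyclo[3.1.0]hex-3-en-1-yl]pentadecyl acetate, via lithium enolate 11 (not isolated), via C2 sulfilimine 12 (not isolated)
Conditions: LiN(iPr)2 (1.1 equiv), THF, −78 °C; PhS(Cl)=NtBu (1.3 equiv), −78 °C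
Reagents that add atoms: none
Why: Mukaiyama dehydrogenation: C2 is the only enolisable position of the ketone (C5 is quaternary), enolate 11 is sulfenylated at C2 to 12, and 12 undergoes syn-elimination with a C3–H already at −78 °C, where acetate and oxirane should stay untouched; palladium-based dehydrogenation is avoided because zerovalent palladium could ionise the vinyl oxirane of 13.

Step 8
Reactants: 13 epoxy enone acetate
Product: 14 (4R,5S)-4-acetoxy-5-[(1S)-1-acetoxypentadecyl]-5-hydroxycyclopent-2-en-1-one (target)
Conditions: AcOH, NaOAc, 50 °C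
Reagents that add atoms: acetic acid, CC(=O)O
Why: Acid-assisted SN2 acetolysis of a 4,5-epoxycyclopentenone: C5 is quaternary and α to the ketone and therefore inert, so acetate attacks the allylic C4 anti to the oxirane oxygen, inverting C4 from S to R and releasing the C5–OH with retention (trans 4-OAc/5-OH); the C6 acetate sits on the face of attack and can only assist delivery from that face, and elimination is impossible because C5 bears no hydrogen.

Compound list
1 | 2-bromocyclopent-2-en-1-one | O=C1CCC=C1Br | starting material
2 | 6-bromo-1,4-dioxaspiro[4.4]non-6-ene | BrC1=CCCC12OCCO2 | intermediate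
3 | (1,4-dioxaspiro[4.4]non-6-en-6-yl)lithium | [Li]C1=CCCC12OCCO2 | intermediate
4 | 1,4-dioxaspiro[4.4]non-6-ene-6-carbaldehyde | O=CC1=CCCC12OCCO2 | intermediate
5 | 1-iodotetradecane | CCCCCCCCCCCCCCI | starting material
6 | ditetradecylzinc | CCCCCCCCCCCCCC[Zn]CCCCCCCCCCCCCC | intermediate
7 | tetradecylzinc (1S)-1-(1,4-dioxaspiro[4.4]non-6-en-6-yl)pentadecan-1-olate | CCCCCCCCCCCCCC[C@H](O[Zn]CCCCCCCCCCCCCC)C1=CCCC12OCCO2 | intermediate
8 | (1S)-1-[(1S,5S)-spiro[6-oxabicyclo[3.1.0]hexane-2,2'-[1,3]dioxolan]-1-yl]pentadecan-1-ol | CCCCCCCCCCCCCC[C@H](O)[C@]12O[C@H]1CCC23OCCO3 | intermediate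
9 | (1S,5S)-1-[(1S)-1-hydroxypentadecyl]-6-oxabicyclo[3.1.0]hexan-2-one | CCCCCCCCCCCCCC[C@H](O)[C@]12O[C@H]1CCC2=O | intermediate
10 | (1S)-1-[(1R,5S)-2-oxo-6-oxabicyclo[3.1.0]hexan-1-yl]pentadecyl acetate | CCCCCCCCCCCCCC[C@H](OC(C)=O)[C@]12O[C@H]1CCC2=O | intermediate
11 | lithium enolate of 10 (C1–OLi, C1=C2) | CCCCCCCCCCCCCC[C@H](OC(C)=O)[C@]12O[C@H]1CC=C2O[Li] | intermediate
12 | C2-(N-tert-butyl-S-phenylsulfinimidoyl) derivative of 10 (C2 and S configuration undefined) | CCCCCCCCCCCCCC[C@H](OC(C)=O)[C@]12O[C@H]1CC(C2=O)S(=NC(C)(C)C)c1ccccc1 | intermediate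
13 | (1S)-1-[(1S,5S)-2-oxo-6-oxabicyclo[3.1.0]hex-3-en-1-yl]pentadecyl acetate | CCCCCCCCCCCCCC[C@H](OC(C)=O)[C@]12O[C@H]1C=CC2=O | intermediate
14 | (4R,5S)-4-acetoxy-5-[(1S)-1-acetoxypentadecyl]-5-hydroxycyclopent-2-en-1-one | CCCCCCCCCCCCCC[C@H](OC(C)=O)[C@@]1(O)C(=O)C=C[C@H]1OC(C)=O | target

Total step count: 8. Longest linear sequence: 7 (steps 1, 2, 4, 5, 6, 7, 8); step 3 is a one-step side branch.

Steps most likely to fail

Step 4. Alkyl transfer from the long-chain zinc reagent may be slow. Coordination of the ketal oxygens to zinc may erode enantioface selection. Facial control in the epoxidation may be incomplete. The fallback sets out from 4 and comes back at 8. It forms the same C6–C7 bond without a catalyst and moves all stereocontrol into a resolution. Tetradecylmagnesium chloride (THF, −78 °C) should add to 4 to give the racemic allylic alcohol 1-(1,4-dioxaspiro[4.4]non-6-en-6-yl)pentadecan-1-ol F1. A Sharpless kinetic resolution (Ti(OiPr)4, L-(+)-DIPT, TBHP 0.6 equiv, 4 Å molecular sieves, CH2Cl2, −20 °C) should then epoxidise the (S)-enantiomer rapidly and erythro-selectively to 8. This leaves the slow-reacting (1R)-1-(1,4-dioxaspiro[4.4]non-6-en-6-yl)pentadecan-1-ol F2 to be separated by chromatography.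

Step 5. The oxirane may be opened by acid before the inductively deactivated ketal is cleaved. The fallback sets out from 8 and comes back at 14. It makes the opening deliberate and early instead of late. Dilute H2SO4 in THF–H2O at 50 °C should drive both ketal cleavage and anti hydrolysis of the oxirane at C4 to completion. This gives (2S,3R)-2,3-dihydroxy-2-[(1S)-1-hydroxypentadecyl]cyclopentan-1-one F3. Ac2O/pyridine should acetylate only the two secondary hydroxyls, giving (1R,2S)-2-[(1S)-1-acetoxypentadecyl]-2-hydroxy-3-oxocyclopentyl acetate F4. 2-Iodoxybenzoic acid (IBX) in DMSO at 70 °C should then dehydrogenate C2–C3 to 14.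

Step 8. Intermolecular attack at C4 beside the quaternary centre may be sluggish. Conjugate addition may compete, or the epoxy enone may degrade on heating. The fallback sets out from 13 and comes back at 14. It replaces external acetate by hydrolytic opening with participation of the C6 acetate, followed by reacetylation. Catalytic HClO4 in THF–H2O at 0 °C should open the oxirane anti at C4. The expected product is (1S)-1-[(1R,5R)-1,5-dihydroxy-2-oxocyclopent-3-en-1-yl]pentadecyl acetate F5. It may be accompanied by its acetyl-migrated isomer (1R,5S)-5-hydroxy-5-[(1S)-1-hydroxypentadecyl]-4-oxocyclopent-2-en-1-yl acetate F6. Both should converge on 14 with Ac2O/pyridine, which leaves the tertiary C5–OH free.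

Further compounds
F1 | step 4 | rac-1-(1,4-dioxaspiro[4.4]non-6-en-6-yl)pentadecan-1-ol | CCCCCCCCCCCCCCC(O)C1=CCCC12OCCO2
F2 | step 4 | (1R)-1-(1,4-dioxaspiro[4.4]non-6-en-6-yl)pentadecan-1-ol | CCCCCCCCCCCCCC[C@@H](O)C1=CCCC12OCCO2
F3 | step 5 | (2S,3R)-2,3-dihydroxy-2-[(1S)-1-hydroxypentadecyl]cyclopentan-1-one | CCCCCCCCCCCCCC[C@H](O)[C@@]1(O)C(=O)CC[C@H]1O
F4 | step 5 | (1R,2S)-2-[(1S)-1-acetoxypentadecyl]-2-hydroxy-3-oxocyclopentyl acetate | CCCCCCCCCCCCCC[C@H](OC(C)=O)[C@@]1(O)C(=O)CC[C@H]1OC(C)=O
F5 | step 8 | (1S)-1-[(1R,5R)-1,5-dihydroxy-2-oxocyclopent-3-en-1-yl]pentadecyl acetate | CCCCCCCCCCCCCC[C@H](OC(C)=O)[C@@]1(O)C(=O)C=C[C@H]1O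
F6 | step 8 | (1R,5S)-5-hydroxy-5-[(1S)-1-hydroxypentadecyl]-4-oxocyclopent-2-en-1-yl acetate | CCCCCCCCCCCCCC[C@H](O)[C@@]1(O)C(=O)C=C[C@H]1OC(C)=O
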